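**Plan**

- Retrosynthesis: the O8 angelate ester is cut first. The C6–C7 bond is then cut together with the O6–C12 lactone bond, which opens both rings to an acyclic enal / 2-(bromomethyl)enoate. Further cuts are C7–C11 (acrylate unit), C10–C14 (ester carbon), C9–C10 (fragment union) and C1≡C10 (one-carbon homologation).
- Enabling feature: C6–C7 is the one bond common to the ten-membered carbocycle (C1–C10) and the γ-lactone (O6–C6–C7–C11–C12). C6 is allylic to C4=C5, so it is an enal carbonyl before closure. C7 is the γ-carbon of the C13–C11(C12)=C7 allyl unit. The ring-cis C1=C10 enoate already folds the open chain.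
- Forward: fragment 1 (C1–C6, C15 and the added C10, from geraniol) and fragment 2 (C7–C9, from (S)-solketal) are joined at C9–C10. C14 is added by carbonylation, both chain ends are oxidized, and C11–C13 are attached at C7. The carbocycle and then the lactone close in one operation; acylation and desilylation finish.
- Stereochemistry: C8 comes from (S)-solketal. C9 is set by chelation-controlled alkynylzinc addition (8,9-syn). C6 and C7 are set in the ring closure (chair transition state, relayed from C8). The 4E olefin comes from geraniol, the C1=C10 geometry from syn-hydrostannation followed by stereoretentive Sn→I→CO2Me exchange, and the Z side chain from angelic acid.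

Key step: step 19

Remark: atom numbers C1–C15 are the germacrane numbers of the target and are kept for the open-chain intermediates.
Remark: the epoxide of step 2 is racemic and the adduct of step 17 is a C7 epimer mixture; both centres are erased downstream and are drawn without configuration.
Remark: species that persist in the flask before reacting on (organometallics, the diol of step 3, the mixed anhydride of step 21) are numbered as intermediates; catalyst-bound and fleeting species are not.

**Route**

Step 1
Reactants: 1 geraniol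
Product: 2 geranyl tert-butyldiphenylsilyl ether
Conditions: TBDPSCl, imidazole, CH2Cl2, 0 °C → rt
Reagents that add atoms: tert-butyl(chloro)diphenylsilane (TBDPSCl), CC(C)(C)[Si](Cl)(c1ccccc1)c1ccccc1
Why: Imidazole-promoted silylation of a primary allylic alcohol is routine, and the TBDPS ether is chosen because it withstands the acidic, basic and organometallic steps up to step 15.

Step 2
Reactants: 2 geranyl tert-butyldiphenylsilyl ether
Product: 3 racemic epoxide of the isopropylidene olefin of 2
Conditions: mCPBA, CH2Cl2, −20 → 0 °C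
Reagents that add atoms: 3-chloroperbenzoic acid (mCPBA), O=C(OO)c1cccc(Cl)c1
Why: Prilezhaev epoxidation should pick the remote isopropylidene olefin because the other trisubstituted olefin is deactivated inductively by the allylic silyloxy group; the new centre is racemic and disappears in step 3.

Step 3
Reactants: 3 racemic epoxide
Product: 5 (4E)-6-[(tert-butyldiphenylsilyl)oxy]-4-methylhex-4-enal, via vicinal diol 4 (not isolated)
Conditions: H5IO6, THF/H2O, 0 °C
Reagents that add atoms: none
Why: Acid-catalysed hydration of the epoxide (water entering at the tertiary carbon) followed in the same flask by Malaprade glycol cleavage should give the aldehyde and acetone, so the aldehyde oxygen is the former epoxide oxygen and the E olefin and the silyl ether stay untouched.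

Step 4
Reactants: 5 (4E)-6-[(tert-butyldiphenylsilyl)oxy]-4-methylhex-4-enal
Product: 6 fragment 1: tert-butyl{[(2E)-3-methylhept-2-en-6-yn-1-yl]oxy}diphenylsilane
Conditions: dimethyl (1-diazo-2-oxopropyl)phosphonate, K2CO3, MeOH, 0 °C → rt
Reagents that add atoms: dimethyl (1-diazo-2-oxopropyl)phosphonate (Ohira–Bestmann reagent), CC(=O)C(=[N+]=[N-])P(=O)(OC)OC
Why: The Ohira–Bestmann variant of the Seyferth–Gilbert homologation turns the aldehyde into the terminal alkyne under mild carbonate conditions that spare the TBDPS ether and the E olefin; the carbon added becomes C10.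

Step 5
Reactants: 7 (S)-solketal
Product: 8 tert-butyl{[(4R)-2,2-dimethyl-1,3-dioxolan-4-yl]methoxy}diphenylsilane
Conditions: TBDPSCl, imidazole, DMF, rt
Reagents that add atoms: tert-butyl(chloro)diphenylsilane (TBDPSCl), CC(C)(C)[Si](Cl)(c1ccccc1)c1ccccc1
Why: Standard silylation of the primary alcohol; the stereocentre is not touched (the descriptor changes only through the priority rules).

Step 6
Reactants: 8 silylated solketal
Product: 9 (2R)-3-[(tert-butyldiphenylsilyl)oxy]propane-1,2-diol
Conditions: AcOH/H2O (4:1), 40 °C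
Reagents that add atoms: none
Why: Acid-catalysed acetonide hydrolysis; the TBDPS ether tolerates aqueous acetic acid and no bond to the stereocentre is broken.

Step 7
Reactants: 9 (2R)-3-[(tert-butyldiphenylsilyl)oxy]propane-1,2-diol
Product: 10 (4R)-4-{[(tert-butyldiphenylsilyl)oxy]methyl}-2-(4-methoxyphenyl)-1,3-dioxolane (both acetal epimers)
Conditions: 4-MeOC6H4CH(OMe)2, PPTS (cat.), CH2Cl2, rt
Reagents that add atoms: 4-methoxybenzaldehyde dimethyl acetal, COc1ccc(C(OC)OC)cc1
Why: Acid-catalysed transacetalization gives the five-membered p-methoxybenzylidene acetal of the 1,2-diol; the acetal centre is removed in step 8.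

Step 8
Reactants: 10 p-methoxybenzylidene acetal
Product: 11 (2R)-3-[(tert-butyldiphenylsilyl)oxy]-2-[(4-methoxybenzyl)oxy]propan-1-ol
Conditions: i-Bu2AlH, CH2Cl2, −78 → 0 °C
Reagents that add atoms: none
Why: Reductive acetal opening: the aluminium hydride binds the less hindered primary oxygen, that C–O bond breaks and hydride goes to the oxocarbenium ion, so the PMB group stays on the secondary oxygen and the primary alcohol is freed.

Step 9
Reactants: 11 primary alcohol
Product: 12 fragment 2: (2S)-3-[(tert-butyldiphenylsilyl)oxy]-2-[(4-methoxybenzyl)oxy]propanal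
Conditions: Dess–Martin periodinane, CH2Cl2, 0 °C → rt; used at once
Reagents that add atoms: none
Why: Dess–Martin oxidation is non-basic, so the α-alkoxy aldehyde should form without epimerization of the future C8.

Step 10
Reactants: 6 fragment 1 (enyne); 12 fragment 2 (aldehyde)
Product: 15 C1–C10 propargylic alcohol (8S,9S; 8,9-syn), via lithium acetylide 13 (not isolated), via alkynylzinc bromide 14 (not isolated)
Conditions: 6, n-BuLi, Et2O, −78 °C; ZnBr2, 0 °C; then 12, −78 → 0 °C
Reagents that add atoms: none
Why: 1,2-Addition of an alkynylzinc bromide under Cram chelate control: zinc bridges the carbonyl oxygen and the α-PMB ether oxygen (the bulky β-silyl ether does not chelate) and the acetylide attacks the face away from the CH2OTBDPS group, which sets C9 syn to C8 and forms the C9–C10 bond.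

Step 11
Reactants: 15 propargylic alcohol
Product: 16 (E)-vinylstannane with tin on C10
Conditions: Bu3SnH, PdCl2(PPh3)2 (cat.), THF, 0 °C → rt
Reagents that add atoms: tributyltin hydride, CCCC[SnH](CCCC)CCCC
Why: Palladium-catalysed hydrostannation adds H and Sn syn, with tin on the alkyne carbon next to the carbinol (the usual regiochemistry for secondary propargylic alcohols), which places H1 cis to tin and fixes the ring-cis C1=C10 geometry.

Step 12
Reactants: 16 vinylstannane
Product: 17 (E)-vinyl iodide with iodine on C10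
Conditions: I2, CH2Cl2, 0 °C
Reagents that add atoms: iodine, II
Why: Iododestannylation is an ipso substitution with retention of olefin geometry and is much faster than any reaction of iodine with the trisubstituted olefin or the PMB ether.

Step 13
Reactants: 17 vinyl iodide
Product: 18 C9 tert-butyldimethylsilyl ether of 17
Conditions: TBSOTf, 2,6-lutidine, CH2Cl2, −78 → 0 °C
Reagents that add atoms: tert-butyldimethylsilyl trifluoromethanesulfonate (TBSOTf), CC(C)(C)[Si](C)(C)OS(=O)(=O)C(F)(F)F
Why: The silyl triflate with a hindered base silylates the crowded secondary alcohol; a secondary TBS ether is chosen because it outlasts the primary TBDPS ethers in step 15 and comes off under acidic fluoride at the end.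

Step 14
Reactants: 18 silylated vinyl iodide
Product: 19 C14 methyl enoate with both primary TBDPS ethers
Conditions: CO (1 atm), Pd(PPh3)4 (cat.), Et3N, MeOH/DMF, 60 °C
Reagents that add atoms: carbon monoxide, [C-]#[O+]; methanol, CO
Why: Palladium-catalysed methoxycarbonylation of a vinyl iodide (oxidative addition, CO insertion, methanolysis) proceeds with retention, so CO2Me ends up cis to H1 as in the target.

Step 15
Reactants: 19 bis-TBDPS enoate
Product: 20 C6,C7-diol
Conditions: NH4F, MeOH, 50 °C
Reagents that add atoms: none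
Why: Fluoride-mediated desilylation under near-neutral conditions should remove the two unhindered primary TBDPS ethers well before the secondary TBS ether, which is shielded by the enoate carbon and the C8 ether; methanol cannot scramble the methyl ester.

Step 16
Reactants: 20 diol
Product: 21 C6,C7-dialdehyde
Conditions: Dess–Martin periodinane (excess), CH2Cl2, 0 °C → rt; used at once
Reagents that add atoms: none
Why: Dess–Martin oxidation converts the allylic alcohol to the E enal and the other primary alcohol to the α-alkoxy aldehyde in one operation, without base and therefore without epimerization at C8 or olefin isomerization.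

Step 17
Reactants: 21 dialdehyde; 22 methyl acrylate
Product: 23 Morita–Baylis–Hillman adduct at C7 (both C7 epimers)
Conditions: 22 (excess), DABCO, MeOH, rt
Reagents that add atoms: none
Why: In the Morita–Baylis–Hillman reaction the amine–acrylate zwitterion should add to the inductively activated α-alkoxy aldehyde far faster than to the β,β-disubstituted enal, a poor acceptor in this reaction; this forms C7–C11, and the C7 carbinol centre is erased in step 18.

Step 18
Reactants: 23 Morita–Baylis–Hillman adduct
Product: 24 seco (Z)-allylic bromide, the ring-closure precursor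
Conditions: NBS, Me2S, CH2Cl2, 0 °C → rt
Reagents that add atoms: N-bromosuccinimide, O=C1CCC(=O)N1Br
Why: The Corey–Kim-type sulfonium reagent activates the alcohol as an alkoxysulfonium ion and bromide attacks C13 in the SN2′ sense, which is the established route from Morita–Baylis–Hillman alcohols to (Z)-2-(bromomethyl)alk-2-enoates and leaves the aldehyde, esters and ethers alone.

Step 19
Reactants: 24 seco allylic bromide
Product: 27 melampolide core (8-O-PMB, 9-O-TBS, 6,12-olide), via allylchromium dichloride 25 (not isolated), via chromium alkoxide 26 (not isolated)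
Conditions: CrCl2 (excess), THF, rt, slow addition of 24 (high dilution); aq. NH4Cl
Reagents that add atoms: none
Why: CrCl2 reduces the C13–Br bond by two one-electron transfers to the allylchromium 25 (trivalent chromium on C13), which adds through its γ-carbon C7 to the C6 enal carbonyl in a six-membered chair (SE2′ 1,2-addition), and the chromium alkoxide 26 then acylates itself on the C12 methyl ester. The closest known reaction type is the intramolecular Nozaki–Hiyama–Kishi (chromium Barbier) allylation of an aldehyde by a 2-(bromomethyl)alk-2-enoate, which is known to close ten-membered germacranolide rings with formation of the α-methylene lactone. The carbocycle closes 10-exo-trig at the aldehyde (C7 in the ring, C11=C13 left exocyclic) and the lactone closes 5-exo-trig by attack of O6 on C12, in that order. C6 is set by the chair, in which C5 and C8 are both pseudo-equatorial and give the 6,7-anti (trans-lactone) relationship; the allylchromium geometry this needs (C8 trans to CH2Cr) is reachable from either bromide isomer by 1,3-metal shift. C7 is set by the C8 stereocentre: its C–H bond eclipses the allyl plane on the ester side (A(1,3) strain), the C9 arm lies anti to the forming bond and the PMB ether flanks it, which corresponds to (6R,7S). The step needs attack on the aldehyde only (inherent to allylchromium, which ignores the C14 ester and the ethers), ring closure over oligomerization (high dilution plus the turn imposed by the ring-cis C1=C10 enoate and the s-trans enal) and the correct C7 face; this last point rests on the C8 centre alone and is the least certain part of the route.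

Step 20
Reactants: 27 8-O-PMB lactone
Product: 28 8-hydroxy lactone
Conditions: DDQ, CH2Cl2/pH 7 buffer, 0 °C
Reagents that add atoms: none
Why: DDQ oxidizes only the electron-rich PMB ether (hydride abstraction to the oxocarbenium ion, then hydrolysis), so the TBS ether, both olefins and the α-methylene lactone should survive.

Step 21
Reactants: 28 8-hydroxy lactone; 29 angelic acid
Product: 31 9-O-TBS polymatin A, via mixed anhydride 30 (not isolated)
Conditions: 29, 2,4,6-Cl3C6H2COCl, Et3N, toluene, rt; then 28, 80 °C
Reagents that add atoms: none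
Why: Yamaguchi-type esterification through the preformed mixed anhydride without a nucleophilic catalyst: the trichlorobenzoyl carbonyl is shielded so the alcohol attacks the angeloyl carbonyl, and without DMAP there is no reversible conjugate addition that would turn the Z angelate into the E tiglate.

Step 22
Reactants: 31 9-O-TBS polymatin A
Product: 32 polymatin A
Conditions: HF·pyridine, pyridine, THF, 0 °C → rt
Reagents that add atoms: none
Why: Fluoride desilylation under acidic conditions generates no alkoxide, so the angelate should not migrate from O8 to O9 and the α-methylene lactone and both enoates stay intact.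

**Compound list**

1 | geraniol, (2E)-3,7-dimethylocta-2,6-dien-1-ol | CC(C)=CCC/C(C)=C/CO | starting material
2 | tert-butyl{[(2E)-3,7-dimethylocta-2,6-dien-1-yl]oxy}diphenylsilane | CC(C)=CCC/C(C)=C/CO[Si](c1ccccc1)(c1ccccc1)C(C)(C)C | intermediate
3 | tert-butyl{[(2E)-5-(3,3-dimethyloxiran-2-yl)-3-methylpent-2-en-1-yl]oxy}diphenylsilane (racemic) | CC1(C)OC1CC/C(C)=C/CO[Si](c1ccccc1)(c1ccccc1)C(C)(C)C | intermediate
4 | (6E)-8-[(tert-butyldiphenylsilyl)oxy]-2,6-dimethyloct-6-ene-2,3-diol (racemic, not isolated) | CC(C)(O)C(O)CC/C(C)=C/CO[Si](c1ccccc1)(c1ccccc1)C(C)(C)C | intermediate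
5 | (4E)-6-[(tert-butyldiphenylsilyl)oxy]-4-methylhex-4-enal | O=CCC/C(C)=C/CO[Si](c1ccccc1)(c1ccccc1)C(C)(C)C | intermediate
6 | fragment 1, tert-butyl{[(2E)-3-methylhept-2-en-6-yn-1-yl]oxy}diphenylsilane | C#CCC/C(C)=C/CO[Si](c1ccccc1)(c1ccccc1)C(C)(C)C | intermediate
7 | (S)-solketal, [(4S)-2,2-dimethyl-1,3-dioxolan-4-yl]methanol | OC[C@H]1COC(C)(C)O1 | starting material
8 | tert-butyl{[(4R)-2,2-dimethyl-1,3-dioxolan-4-yl]methoxy}diphenylsilane | CC(C)(C)[Si](c1ccccc1)(c1ccccc1)OC[C@H]1COC(C)(C)O1 | intermediate
9 | (2R)-3-[(tert-butyldiphenylsilyl)oxy]propane-1,2-diol | CC(C)(C)[Si](c1ccccc1)(c1ccccc1)OC[C@H](O)CO | intermediate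
10 | (4R)-4-{[(tert-butyldiphenylsilyl)oxy]methyl}-2-(4-methoxyphenyl)-1,3-dioxolane (acetal epimers) | CC(C)(C)[Si](c1ccccc1)(c1ccccc1)OC[C@H]1COC(c2ccc(OC)cc2)O1 | intermediate
11 | (2R)-3-[(tert-butyldiphenylsilyl)oxy]-2-[(4-methoxybenzyl)oxy]propan-1-ol | CC(C)(C)[Si](c1ccccc1)(c1ccccc1)OC[C@H](OCc1ccc(OC)cc1)CO | intermediate
12 | fragment 2, (2S)-3-[(tert-butyldiphenylsilyl)oxy]-2-[(4-methoxybenzyl)oxy]propanal | O=C[C@@H](OCc1ccc(OC)cc1)CO[Si](c1ccccc1)(c1ccccc1)C(C)(C)C | intermediate
13 | lithium acetylide of 6 (not isolated) | [Li]C#CCC/C(C)=C/CO[Si](c1ccccc1)(c1ccccc1)C(C)(C)C | intermediate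
14 | alkynylzinc bromide of 6 (not isolated) | Br[Zn]C#CCC/C(C)=C/CO[Si](c1ccccc1)(c1ccccc1)C(C)(C)C | intermediate
15 | (2S,3S,8E)-1,10-bis[(tert-butyldiphenylsilyl)oxy]-2-[(4-methoxybenzyl)oxy]-8-methyldec-8-en-4-yn-3-ol (germacrane 8S,9S, 8,9-syn) | CC(C)(C)[Si](c1ccccc1)(c1ccccc1)OC/C=C(\C)CCC#C[C@H](O)[C@@H](OCc1ccc(OC)cc1)CO[Si](c1ccccc1)(c1ccccc1)C(C)(C)C | intermediate
16 | (2S,3R,4E,8E)-1,10-bis[(tert-butyldiphenylsilyl)oxy]-2-[(4-methoxybenzyl)oxy]-8-methyl-4-(tributylstannyl)deca-4,8-dien-3-ol | CC(C)(C)[Si](c1ccccc1)(c1ccccc1)OC/C=C(\C)CC/C=C(/[Sn](CCCC)(CCCC)CCCC)[C@H](O)[C@@H](OCc1ccc(OC)cc1)CO[Si](c1ccccc1)(c1ccccc1)C(C)(C)C | intermediate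
17 | (2S,3R,4E,8E)-1,10-bis[(tert-butyldiphenylsilyl)oxy]-4-iodo-2-[(4-methoxybenzyl)oxy]-8-methyldeca-4,8-dien-3-ol | CC(C)(C)[Si](c1ccccc1)(c1ccccc1)OC/C=C(\C)CC/C=C(/I)[C@H](O)[C@@H](OCc1ccc(OC)cc1)CO[Si](c1ccccc1)(c1ccccc1)C(C)(C)C | intermediate
18 | (2S,3R,4E,8E)-3-[(tert-butyldimethylsilyl)oxy]-1,10-bis[(tert-butyldiphenylsilyl)oxy]-4-iodo-2-[(4-methoxybenzyl)oxy]-8-methyldeca-4,8-diene | CC(C)(C)[Si](c1ccccc1)(c1ccccc1)OC/C=C(\C)CC/C=C(/I)[C@H](O[Si](C)(C)C(C)(C)C)[C@@H](OCc1ccc(OC)cc1)CO[Si](c1ccccc1)(c1ccccc1)C(C)(C)C | intermediate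
19 | methyl (2E,6E)-2-{(1S,2S)-1-[(tert-butyldimethylsilyl)oxy]-3-[(tert-butyldiphenylsilyl)oxy]-2-[(4-methoxybenzyl)oxy]propyl}-8-[(tert-butyldiphenylsilyl)oxy]-6-methylocta-2,6-dienoate | CC(C)(C)[Si](c1ccccc1)(c1ccccc1)OC/C=C(\C)CC/C=C(/C(=O)OC)[C@H](O[Si](C)(C)C(C)(C)C)[C@@H](OCc1ccc(OC)cc1)CO[Si](c1ccccc1)(c1ccccc1)C(C)(C)C | intermediate
20 | methyl (2E,6E)-2-{(1S,2S)-1-[(tert-butyldimethylsilyl)oxy]-3-hydroxy-2-[(4-methoxybenzyl)oxy]propyl}-8-hydroxy-6-methylocta-2,6-dienoate | OC/C=C(\C)CC/C=C(/C(=O)OC)[C@H](O[Si](C)(C)C(C)(C)C)[C@@H](OCc1ccc(OC)cc1)CO | intermediate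
21 | methyl (2E,6E)-2-{(1S,2R)-1-[(tert-butyldimethylsilyl)oxy]-2-[(4-methoxybenzyl)oxy]-3-oxopropyl}-6-methyl-8-oxoocta-2,6-dienoate | O=C/C=C(\C)CC/C=C(/C(=O)OC)[C@H](O[Si](C)(C)C(C)(C)C)[C@@H](OCc1ccc(OC)cc1)C=O | intermediate
22 | methyl acrylate | C=CC(=O)OC | starting material
23 | methyl (4S,5S,6E,10E)-5-[(tert-butyldimethylsilyl)oxy]-3-hydroxy-6-(methoxycarbonyl)-4-[(4-methoxybenzyl)oxy]-10-methyl-2-methylidene-12-oxododeca-6,10-dienoate (C3 epimers; C3 is germacrane C7) | O=C/C=C(\C)CC/C=C(/C(=O)OC)[C@H](O[Si](C)(C)C(C)(C)C)[C@@H](OCc1ccc(OC)cc1)C(O)C(=C)C(=O)OC | intermediate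
24 | methyl (2Z,4S,5S,6E,10E)-2-(bromomethyl)-5-[(tert-butyldimethylsilyl)oxy]-6-(methoxycarbonyl)-4-[(4-methoxybenzyl)oxy]-10-methyl-12-oxododeca-2,6,10-trienoate | O=C/C=C(\C)CC/C=C(/C(=O)OC)[C@H](O[Si](C)(C)C(C)(C)C)[C@@H](OCc1ccc(OC)cc1)/C=C(\CBr)C(=O)OC | intermediate
25 | allylchromium dichloride from 24 (trivalent chromium on C13, drawn as the Z isomer, solvent ligands omitted, not isolated) | O=C/C=C(\C)CC/C=C(/C(=O)OC)[C@H](O[Si](C)(C)C(C)(C)C)[C@@H](OCc1ccc(OC)cc1)/C=C(\C[Cr](Cl)Cl)C(=O)OC | intermediate
26 | dichlorochromium C6-alkoxide of the ring-closed ten-membered hydroxy ester (configuration as in 27, not isolated) | C=C(C(=O)OC)[C@H]1[C@H](O[Cr](Cl)Cl)/C=C(\C)CC/C=C(/C(=O)OC)[C@H](O[Si](C)(C)C(C)(C)C)[C@H]1OCc2ccc(OC)cc2 | intermediate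
27 | methyl (3aS,4S,5S,6E,10E,11aR)-5-[(tert-butyldimethylsilyl)oxy]-4-[(4-methoxybenzyl)oxy]-10-methyl-3-methylidene-2-oxo-2,3,3a,4,5,8,9,11a-octahydrocyclodeca[b]furan-6-carboxylate | C=C1C(=O)O[C@@H]2/C=C(\C)CC/C=C(/C(=O)OC)[C@H](O[Si](C)(C)C(C)(C)C)[C@@H](OCc3ccc(OC)cc3)[C@@H]12 | intermediate
28 | methyl (3aR,4S,5S,6E,10E,11aR)-5-[(tert-butyldimethylsilyl)oxy]-4-hydroxy-10-methyl-3-methylidene-2-oxo-2,3,3a,4,5,8,9,11a-octahydrocyclodeca[b]furan-6-carboxylate (same geometry as 27; the 3a descriptor changes by priority only) | C=C1C(=O)O[C@@H]2/C=C(\C)CC/C=C(/C(=O)OC)[C@H](O[Si](C)(C)C(C)(C)C)[C@@H](O)[C@@H]12 | intermediate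
29 | angelic acid, (2Z)-2-methylbut-2-enoic acid | C/C=C(/C)C(=O)O | starting material
30 | (2Z)-2-methylbut-2-enoic 2,4,6-trichlorobenzoic anhydride (not isolated) | C/C=C(/C)C(=O)OC(=O)c1c(Cl)cc(Cl)cc1Cl | intermediate
31 | 9-O-TBS polymatin A, methyl (3aS,4S,5S,6E,10E,11aR)-5-[(tert-butyldimethylsilyl)oxy]-10-methyl-4-{[(2Z)-2-methylbut-2-enoyl]oxy}-3-methylidene-2-oxo-2,3,3a,4,5,8,9,11a-octahydrocyclodeca[b]furan-6-carboxylate | C=C1C(=O)O[C@@H]2/C=C(\C)CC/C=C(/C(=O)OC)[C@H](O[Si](C)(C)C(C)(C)C)[C@@H](OC(=O)/C(C)=C\C)[C@@H]12 | intermediate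
32 | polymatin A, methyl (3aS,4S,5S,6E,10E,11aR)-5-hydroxy-10-methyl-4-{[(2Z)-2-methylbut-2-enoyl]oxy}-3-methylidene-2-oxo-2,3,3a,4,5,8,9,11a-octahydrocyclodeca[b]furan-6-carboxylate (germacrane 6R,7S,8S,9S) | C=C1C(=O)O[C@@H]2/C=C(\C)CC/C=C(/C(=O)OC)[C@H](O)[C@@H](OC(=O)/C(C)=C\C)[C@@H]12 | target

**Step count and risks**

Total step count: 22 (steps 1–4 fragment 1, steps 5–9 fragment 2, steps 10–22 after the union).
Longest linear sequence: 18 steps (7 → 32: steps 5–9, then 10–22).

Steps most likely to fail:

1. Step 19 (ring closure). The tethered aldehyde may meet the wrong face of the allylchromium γ-carbon, giving a diastereomeric lactone, or the chains may couple with each other instead of closing the ring. The fallback sets out from 23 and comes back at 27. The alcohol 23 would be acetylated (Ac2O, pyridine, CH2Cl2) to the Morita–Baylis–Hillman acetate F1. F1 would then be added slowly to Pd(PPh3)4 (cat.) and InI in THF, where ionization to the π-allylpalladium complex and reductive transmetalation release an allylindium species (trivalent indium) only in low stationary concentration. Its addition to the C6 aldehyde would give the ring-closed hydroxy ester F2, which PPTS (cat.) in CH2Cl2 would lactonize to 27. This umpolung allylation uses another metal, another allyl precursor and catalytic release of the nucleophile, so both the face preference at C7 and the balance between ring closure and oligomerization change.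

2. Step 17 (acrylate addition to the dialdehyde). During the slow amine-mediated reaction the enolizable α-alkoxy aldehyde may epimerize at C8 or lose the C9 silyloxy group by β-elimination, or the enal may compete. The fallback sets out from 21 and comes back at 23. Methyl propiolate would be hydroaluminated with i-Bu2AlH and N-methylmorpholine N-oxide in THF at 0 °C to [1-(methoxycarbonyl)vinyl]diisobutylalane F3. One equivalent of F3 would be added to 21 at −78 °C. This non-basic 1,2-addition of a preformed vinylalane should take the more electrophilic, chelating α-alkoxy aldehyde first and give 23 directly.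

3. Step 21 (angelate formation). Acylation of the hindered C8 hydroxyl may be so slow that the angeloyl unit isomerizes to the tiglate, or the silyl group may shift from O9 to O8. The fallback sets out from 28 and comes back at 31. The alcohol 28 would be esterified with 2-[bis(2,2,2-trifluoroethoxy)phosphoryl]propanoic acid (dicyclohexylcarbodiimide, DMAP cat., CH2Cl2) to the phosphonate ester F4. Still–Gennari olefination of F4 with acetaldehyde (KN(SiMe3)2, 18-crown-6, THF, −78 °C) would then build the Z-trisubstituted enoate on the ester and give 31.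

Further compounds
F1 | step 19 | acetate of 23, methyl (4S,5S,6E,10E)-3-acetoxy-5-[(tert-butyldimethylsilyl)oxy]-6-(methoxycarbonyl)-4-[(4-methoxybenzyl)oxy]-10-methyl-2-methylidene-12-oxododeca-6,10-dienoate (C3 epimers) | O=C/C=C(\C)CC/C=C(/C(=O)OC)[C@H](O[Si](C)(C)C(C)(C)C)[C@@H](OCc1ccc(OC)cc1)C(OC(C)=O)C(=C)C(=O)OC
F2 | step 19 | ring-closed C6 hydroxy ester (ten-membered carbocycle, configuration as in 27) | C=C(C(=O)OC)[C@H]1[C@H](O)/C=C(\C)CC/C=C(/C(=O)OC)[C@H](O[Si](C)(C)C(C)(C)C)[C@H]1OCc2ccc(OC)cc2
F3 | step 17 | [1-(methoxycarbonyl)vinyl]diisobutylalane | C=C(C(=O)OC)[Al](CC(C)C)CC(C)C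
F4 | step 21 | 8-O-{2-[bis(2,2,2-trifluoroethoxy)phosphoryl]propanoyl} derivative of 28 | C=C1C(=O)O[C@@H]2/C=C(\C)CC/C=C(/C(=O)OC)[C@H](O[Si](C)(C)C(C)(C)C)[C@@H](OC(=O)C(C)P(=O)(OCC(F)(F)F)OCC(F)(F)F)[C@@H]12
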